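**Plan**
- Retrosynthesis: the lactone bond C16–O and the alkene C13=C14 are opened together to a trans-cyclopropane (C14–C15–C16) flanked by a C13 tertiary carbinol and a (Z)-enoic acid. This is possible because the E-alkene C13=C14 is homoallylic, through C15, to the oxygen-bearing ring carbon C16 of the butenolide.
- The carbinol is then cut at C12–C13 into a decalin C12 iodide and an enantiopure cyclopropyl methyl ketone. The C4 carboxyl is traced to the 4α-methyl group of (+)-larixol and the C8 carbinol to its exocyclic alkene.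
- Forward: the decalin is taken from larixol (side chain shortened to C12, 4α-methyl oxidised through the 6α-oxygen, C8 hydrated; steps 1–10). The cyclopropane is made from an enynol (steps 11–16). The two are joined at C12–C13 (step 17), and the butenolide ring and the alkene arise last (step 19).
- Stereochemistry: C5, C6, C9 and C10 come from larixol; C4 from the peri geometry of a 1,5-hydrogen transfer; C8 from α-face epoxidation; C16 from a Charette cyclopropanation, transferred with inversion in step 19. The alkenes come from syn-carbocupration (Z) and from the bisected cation (E).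

Key step: step 19

Remark: (+)-larixol is taken as a catalogue diterpene; decalin carbons are C1–C10, chain carbons C11–C16 (C16 = lactone CH), butenolide carbons C17 (C–CH3), C18 (=CH), C19 (C=O); C4′ is the 4α-substituent carbon and C8′ the substituent carbon on C8; all decalin compounds keep 5α-H, 9α-H, 10β-CH3 and the 6α-oxygen of larixol.

**Step 1**
Reactants: 1 (+)-larixol
Product: 2 nor-ketone (6α-hydroxy-8-methylidene decalin with a 3-oxobutyl chain on C9)
Conditions: KMnO4, acetone/H2O, 0 °C to rt
Reagents that add atoms: none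
Why: Permanganate degradation of the tertiary vinyl carbinol (dihydroxylation, glycol cleavage, oxidative decarboxylation), as used to shorten manool and sclareol, should leave the methyl ketone, since the hindered exocyclic alkene and the equatorial 6-hydroxyl react more slowly.

**Step 2**
Reactants: 2 nor-ketone
Product: 3 epoxy acetate (C12 acetate, 8α-O/C8′ spiro-epoxide, free 6α-OH)
Conditions: CF3CO3H, Na2HPO4, CH2Cl2, 0 °C to rt
Reagents that add atoms: trifluoroperacetic acid, OOC(=O)C(F)(F)F
Why: The buffered peracid should effect Baeyer–Villiger oxidation of the methyl ketone (primary alkyl migrates in preference to methyl) and Prilezhaev epoxidation of the exocyclic alkene from the α face, away from the axial C10 methyl, which places the C8 oxygen α.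

**Step 3**
Reactants: 3 epoxy acetate
Product: 4 cyclic ether (O6 bonded to C4′, tetrahydrofuran on the α face; epoxide and acetate kept)
Conditions: PhI(OAc)2, I2, cyclohexane, visible light, rt
Reagents that add atoms: none
Why: In this hypoiodite (Suárez) reaction the 6α-alkoxy radical should abstract hydrogen from the peri 4α-methyl group through a six-membered transition state, and the derived iodide is displaced by O6, as in the steroid 6β-ol to 6β,19-ether conversion; only the α-methyl is within reach, so C4 is set.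

**Step 4**
Reactants: 4 cyclic ether
Product: 5 ether diol (C12-OH, 8α-OH with 8β-CH3, O6–C4′ ether)
Conditions: LiAlH4, THF, 0 °C to rt
Reagents that add atoms: none
Why: Hydride should open the 1,1-disubstituted epoxide at its CH2 terminus (SN2), leaving the tertiary 8α-alcohol with the new methyl β, and should cleave the acetate.

**Step 5**
Reactants: 5 ether diol
Product: 6 ether acetate (C12-OAc, 8α-OH)
Conditions: Ac2O, pyridine, DMAP (cat.), CH2Cl2, 0 °C
Reagents that add atoms: acetic anhydride, CC(=O)OC(C)=O
Why: Acylation should be selective for the primary alcohol, because the tertiary C8 alcohol does not react under these conditions.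

**Step 6**
Reactants: 6 ether acetate
Product: 7 lactone acetate (C4′(=O)–O6 γ-lactone, 8α-OH, C12-OAc)
Conditions: RuCl3·xH2O (cat.), NaIO4, EtOAc/MeCN/H2O, rt
Reagents that add atoms: sodium periodate (oxygen source through RuO4), [Na+].[O-]I(=O)(=O)=O
Why: RuO4 oxidation of a cyclic ether at its O–CH2 position should give the lactone, as in the oxidation of steroid 6β,19-ethers; the tertiary alcohol and the acetate are inert.

**Step 7**
Reactants: 7 lactone acetate
Product: 8 silyl lactone (8-O-SiEt3 ether of 7)
Conditions: Et3SiOTf, 2,6-lutidine, CH2Cl2, −78 to 0 °C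
Reagents that add atoms: triethylsilyl triflate, CC[Si](CC)(CC)OS(=O)(=O)C(F)(F)F
Why: Silyl triflate silylation should protect the tertiary alcohol, which would otherwise close onto C12 later.

**Step 8**
Reactants: 8 silyl lactone
Product: 10 allyl ester diol (C4′ allyl ester, 6α-OH, C12-OH, 8α-OSiEt3), via lithium carboxylate 9 (not isolated)
Conditions: LiOH, THF/H2O, 45 °C; evaporate; allyl bromide, DMF, rt
Reagents that add atoms: lithium hydroxide, [Li+].[OH-]; allyl bromide, C=CCBr
Why: Saponification should open the strained lactone and remove the acetate, and SN2 O-alkylation of the carboxylate gives the ester without activating the hindered acid beside the free 6-hydroxyl.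

**Step 9**
Reactants: 10 allyl ester diol
Product: 11 iodo alcohol (C12-I, 6α-OH)
Conditions: I2, PPh3, imidazole, CH2Cl2, 0 °C
Reagents that add atoms: iodine, II
Why: Appel-type (Garegg–Samuelsson) iodination should take place at the primary alcohol only, the peri-hindered secondary 6-hydroxyl being much slower.

**Step 10**
Reactants: 11 iodo alcohol
Product: 12 decalin iodide (C12-I, 6α,8α-bis(OSiEt3), C4′ allyl ester, 4β-CH3)
Conditions: Et3SiOTf, 2,6-lutidine, CH2Cl2, −78 to 0 °C
Reagents that add atoms: triethylsilyl triflate, CC[Si](CC)(CC)OS(=O)(=O)C(F)(F)F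
Why: Silyl triflate silylation should cap the hindered secondary alcohol before the organometallic step.

**Step 11**
Reactants: 13 (E)-pent-2-en-4-yn-1-ol
Product: 14 [(1R,2R)-2-ethynylcyclopropyl]methanol
Conditions: Zn(CH2I)2·DME (from Et2Zn and CH2I2), (4S,5S)-2-butyl-N,N,N′,N′-tetramethyl-1,3,2-dioxaborolane-4,5-dicarboxamide, CH2Cl2, −10 °C to rt
Reagents that add atoms: diiodomethane (as Zn(CH2I)2), ICI
Why: In this Charette asymmetric Simmons–Smith cyclopropanation the zinc alkoxide bound to the chiral dioxaborolane delivers CH2 to one face of the E-alkene; the (4R,5R) ligand gives the (S,S) series with cinnamyl alcohol, so the (4S,5S) ligand should give the trans (1R,2R) product.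

**Step 12**
Reactants: 14 [(1R,2R)-2-ethynylcyclopropyl]methanol; 15 allyl chloroformate
Product: 18 allyl 3-[(1R,2R)-2-(hydroxymethyl)cyclopropyl]prop-2-ynoate, via O-trimethylsilyl ether 16 (not isolated), via silylated ynoate 17 (not isolated)
Conditions: n-BuLi, THF, −78 °C; Me3SiCl; n-BuLi; 15, −78 °C; then aq. citric acid, MeOH
Reagents that add atoms: none
Why: Transient O-silylation of the lithium alkoxide, deprotonation of the alkyne and C-acylation of the lithium acetylide by the chloroformate should give the ynoate, the silyl ether being cleaved on acidic work-up.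

**Step 13**
Reactants: 18 allyl 3-[(1R,2R)-2-(hydroxymethyl)cyclopropyl]prop-2-ynoate
Product: 19 allyl (Z)-3-[(1R,2R)-2-(hydroxymethyl)cyclopropyl]but-2-enoate
Conditions: Me2CuLi (from CuI and MeLi, 2.2 equiv), THF, −78 °C; aq. NH4Cl
Reagents that add atoms: lithium dimethylcuprate, [Li+].C[Cu-]C
Why: Syn-carbocupration of the ynoate at −78 °C followed by protonation with retention should give the (Z)-β-methyl enoate, with the cyclopropyl carbon cis to the ester; the allyl ester is not substituted at this temperature.

**Step 14**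
Reactants: 19 allyl (Z)-3-[(1R,2R)-2-(hydroxymethyl)cyclopropyl]but-2-enoate
Product: 20 allyl (Z)-3-[(1R,2R)-2-formylcyclopropyl]but-2-enoate
Conditions: Dess–Martin periodinane, NaHCO3, CH2Cl2, rt
Reagents that add atoms: none
Why: Dess–Martin oxidation of the primary alcohol is neutral and should leave the trans-cyclopropane and the Z-enoate untouched.

**Step 15**
Reactants: 20 allyl (Z)-3-[(1R,2R)-2-formylcyclopropyl]but-2-enoate
Product: 21 allyl (Z)-3-[(1R,2R)-2-(1-hydroxyethyl)cyclopropyl]but-2-enoate (both carbinol epimers)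
Conditions: MeMgBr, THF, −78 °C
Reagents that add atoms: methylmagnesium bromide, C[Mg]Br
Why: Grignard 1,2-addition should be selective for the aldehyde over the β,β-disubstituted enoate at −78 °C; the new carbinol centre is oxidised in the next step, so its configuration is irrelevant.

**Step 16**
Reactants: 21 allyl (Z)-3-[(1R,2R)-2-(1-hydroxyethyl)cyclopropyl]but-2-enoate
Product: 22 allyl (Z)-3-[(1R,2R)-2-acetylcyclopropyl]but-2-enoate
Conditions: Dess–Martin periodinane, NaHCO3, CH2Cl2, rt
Reagents that add atoms: none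
Why: Dess–Martin oxidation of the secondary alcohol should give the methyl ketone without epimerising the more stable trans-cyclopropane.

**Step 17**
Reactants: 12 decalin iodide; 22 allyl (Z)-3-[(1R,2R)-2-acetylcyclopropyl]but-2-enoate
Product: 25 tertiary cyclopropyl carbinol bis-allyl ester (C12–C13 bond, C13 epimers, 14R,16R), via alkyllithium 23 (not isolated), via alkylcerium dichloride 24 (not isolated)
Conditions: 12, t-BuLi (2 equiv), Et2O/pentane, −78 °C; CeCl3, THF, −78 °C; 22, −78 °C; aq. NH4Cl
Reagents that add atoms: none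
Why: Iodine–lithium exchange, transmetalation to RCeCl2 and 1,2-addition to the methyl ketone (Imamoto conditions) should suppress enolisation and attack on the hindered or conjugated esters; the C13 epimer mixture is of no consequence because C13 becomes sp2 in step 19.

**Step 18**
Reactants: 25 tertiary cyclopropyl carbinol bis-allyl ester
Product: 26 cyclopropyl carbinol diacid ((Z)-enoic acid and C4′ acid, 6α,8α-bis(OSiEt3), C13 epimers)
Conditions: Pd(PPh3)4 (5 mol %), morpholine, THF, rt; pH 5 phosphate buffer
Reagents that add atoms: none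
Why: Tsuji–Trost deallylation should remove both allyl esters under basic conditions (morpholine traps the allyl groups) that leave the acid-labile cyclopropyl carbinol and the silyl ethers intact.

**Step 19**
Reactants: 26 cyclopropyl carbinol diacid
Product: 27 bis-silyl butenolide acid (6,8-bis-O-SiEt3 ether of the target)
Conditions: Sc(OTf)3 (5 mol %), 4 Å molecular sieves, CH2Cl2, −40 to 0 °C
Reagents that add atoms: none
Why: Proposed new method: Sc(OTf)3 ionises the tertiary C13 carbinol (either epimer) to a bisected cyclopropylcarbinyl cation whose charge is shared with the C14–C16 bond, and the carboxyl oxygen of the (Z)-enoic acid, held beside C16, attacks C16 on the side opposite C14 while that bond breaks and C13=C14 forms, after which proton loss gives the lactone; the closest known reactions are the Julia olefin synthesis (cyclopropylcarbinyl-to-homoallyl opening) and the stereoinvertive substitution of cyclopropyl carbinols by oxygen nucleophiles, neither of which has been run with an internal carboxyl group attacking a ring CH. The butenolide (O–C19–C18=C17–C16) closes in a 5-exo-tet mode, the breaking C14–C16 bond lying outside the new ring. C16 is controlled by the cyclopropane configuration set in step 11, backside attack turning (16R) of 26 into the (R)-lactone carbon of the target. Attack is needed at C16 and not at C15 or C13: five-membered closure at the more substituted ring carbon is favoured over six-membered closure at C15, closure at C13 would span the trans-cyclopropane in a seven-membered ring, the C6 and C8 oxygens are silylated and the C4′ carboxyl cannot reach, and the electron-poor enoate keeps charge off C16 so that the bond breaks only as the oxygen arrives. E geometry is needed at C13=C14 and should follow from the preferred bisected cation, in which the small methyl lies over the ring and the C12 chain sits beside H14, as in the Julia synthesis of trisubstituted alkenes; reversible ionisation lets both C13 epimers pass through this cation. Molecular sieves keep the released water from competing as the nucleophile.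

**Step 20**
Reactants: 27 bis-silyl butenolide acid
Product: 28 CNP0387770.1 (target)
Conditions: HF·pyridine, pyridine, THF, 0 °C to rt
Reagents that add atoms: none
Why: Buffered fluoride desilylation should cleave the tertiary and the hindered secondary triethylsilyl ethers without touching the butenolide, the alkene or the C16 centre.

**Compound list**
1 | (+)-larixol, labda-8(17),14-diene-6α,13-diol (13S) | C=C[C@@](C)(O)CC[C@@H]1[C@@]2(C)CCCC(C)(C)[C@@H]2[C@@H](O)CC1=C | starting material
2 | nor-ketone: 6α-hydroxy-8-methylidene decalin with 3-oxobutyl on C9 | CC(=O)CC[C@@H]1[C@@]2(C)CCCC(C)(C)[C@@H]2[C@@H](O)CC1=C | intermediate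
3 | epoxy acetate: C12-OAc, 8α-O/C8′ spiro-epoxide, 6α-OH | CC(=O)OCC[C@@H]1[C@@]2(C)CCCC(C)(C)[C@@H]2[C@@H](O)C[C@]13CO3 | intermediate
4 | cyclic ether: O6–C4′ tetrahydrofuran (α face), epoxide, C12-OAc | CC(=O)OCC[C@@H]1[C@@]2(C)CCC[C@@](C)(CO3)[C@@H]2[C@@H]3C[C@]14CO4 | intermediate
5 | ether diol: C12-OH, 8α-OH (8β-CH3), O6–C4′ ether | OCC[C@@H]1[C@@]2(C)CCC[C@@](C)(CO3)[C@@H]2[C@@H]3C[C@@]1(C)O | intermediate
6 | ether acetate: C12-OAc, 8α-OH, O6–C4′ ether | CC(=O)OCC[C@@H]1[C@@]2(C)CCC[C@@](C)(CO3)[C@@H]2[C@@H]3C[C@@]1(C)O | intermediate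
7 | lactone acetate: C4′(=O)–O6 γ-lactone, 8α-OH, C12-OAc | CC(=O)OCC[C@@H]1[C@@]2(C)CCC[C@@](C)(C(=O)O3)[C@@H]2[C@@H]3C[C@@]1(C)O | intermediate
8 | silyl lactone: 8-O-SiEt3 ether of 7 | CC(=O)OCC[C@@H]1[C@@]2(C)CCC[C@@](C)(C(=O)O3)[C@@H]2[C@@H]3C[C@@]1(C)O[Si](CC)(CC)CC | intermediate
9 | lithium carboxylate: C4′ carboxylate, 6α-OH, C12-OH, 8α-OSiEt3 | [Li+].OCC[C@@H]1[C@@]2(C)CCC[C@@](C)(C(=O)[O-])[C@@H]2[C@@H](O)C[C@@]1(C)O[Si](CC)(CC)CC | intermediate
10 | allyl ester diol: C4′ allyl ester, 6α-OH, C12-OH, 8α-OSiEt3 | OCC[C@@H]1[C@@]2(C)CCC[C@@](C)(C(=O)OCC=C)[C@@H]2[C@@H](O)C[C@@]1(C)O[Si](CC)(CC)CC | intermediate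
11 | iodo alcohol: C12-I, 6α-OH, 8α-OSiEt3, C4′ allyl ester | ICC[C@@H]1[C@@]2(C)CCC[C@@](C)(C(=O)OCC=C)[C@@H]2[C@@H](O)C[C@@]1(C)O[Si](CC)(CC)CC | intermediate
12 | decalin iodide: C12-I, 6α,8α-bis(OSiEt3), C4′ allyl ester | ICC[C@@H]1[C@@]2(C)CCC[C@@](C)(C(=O)OCC=C)[C@@H]2[C@@H](O[Si](CC)(CC)CC)C[C@@]1(C)O[Si](CC)(CC)CC | intermediate
13 | (E)-pent-2-en-4-yn-1-ol | OC/C=C/C#C | starting material
14 | [(1R,2R)-2-ethynylcyclopropyl]methanol | OC[C@@H]1C[C@H]1C#C | intermediate
15 | allyl chloroformate | C=CCOC(Cl)=O | starting material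
16 | O-trimethylsilyl ether of 14 | C[Si](C)(C)OC[C@@H]1C[C@H]1C#C | intermediate
17 | allyl 3-[(1R,2R)-2-(trimethylsilyloxymethyl)cyclopropyl]prop-2-ynoate | C[Si](C)(C)OC[C@@H]1C[C@H]1C#CC(=O)OCC=C | intermediate
18 | allyl 3-[(1R,2R)-2-(hydroxymethyl)cyclopropyl]prop-2-ynoate | OC[C@@H]1C[C@H]1C#CC(=O)OCC=C | intermediate
19 | allyl (Z)-3-[(1R,2R)-2-(hydroxymethyl)cyclopropyl]but-2-enoate | OC[C@@H]1C[C@H]1/C(C)=C\C(=O)OCC=C | intermediate
20 | allyl (Z)-3-[(1R,2R)-2-formylcyclopropyl]but-2-enoate | O=C[C@@H]1C[C@H]1/C(C)=C\C(=O)OCC=C | intermediate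
21 | allyl (Z)-3-[(1R,2R)-2-(1-hydroxyethyl)cyclopropyl]but-2-enoate, carbinol epimers | CC(O)[C@@H]1C[C@H]1/C(C)=C\C(=O)OCC=C | intermediate
22 | allyl (Z)-3-[(1R,2R)-2-acetylcyclopropyl]but-2-enoate | CC(=O)[C@@H]1C[C@H]1/C(C)=C\C(=O)OCC=C | intermediate
23 | alkyllithium from 12 (C12–Li) | [Li]CC[C@@H]1[C@@]2(C)CCC[C@@](C)(C(=O)OCC=C)[C@@H]2[C@@H](O[Si](CC)(CC)CC)C[C@@]1(C)O[Si](CC)(CC)CC | intermediate
24 | alkylcerium dichloride from 23 (C12–CeCl2) | Cl[Ce](Cl)CC[C@@H]1[C@@]2(C)CCC[C@@](C)(C(=O)OCC=C)[C@@H]2[C@@H](O[Si](CC)(CC)CC)C[C@@]1(C)O[Si](CC)(CC)CC | intermediate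
25 | tertiary cyclopropyl carbinol bis-allyl ester (14R,16R; C13 epimers) | C=CCOC(=O)/C=C(C)\[C@@H]1C[C@H]1C(C)(O)CC[C@@H]2[C@@]3(C)CCC[C@@](C)(C(=O)OCC=C)[C@@H]3[C@@H](O[Si](CC)(CC)CC)C[C@@]2(C)O[Si](CC)(CC)CC | intermediate
26 | cyclopropyl carbinol diacid (14R,16R; C13 epimers) | OC(=O)/C=C(C)\[C@@H]1C[C@H]1C(C)(O)CC[C@@H]2[C@@]3(C)CCC[C@@](C)(C(=O)O)[C@@H]3[C@@H](O[Si](CC)(CC)CC)C[C@@]2(C)O[Si](CC)(CC)CC | intermediate
27 | bis-silyl butenolide acid (6,8-bis-O-SiEt3 ether of the target) | CC1=CC(=O)O[C@@H]1C/C=C(\C)CC[C@@H]1[C@@]2(C)CCC[C@@](C)(C(=O)O)[C@@H]2[C@@H](O[Si](CC)(CC)CC)C[C@@]1(C)O[Si](CC)(CC)CC | intermediate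
28 | CNP0387770.1 | CC1=CC(=O)O[C@@H]1C/C=C(\C)CC[C@@H]1[C@@]2(C)CCC[C@@](C)(C(=O)O)[C@@H]2[C@@H](O)C[C@@]1(C)O | target

**Step count and risks**
Total: 20 steps. Longest linear sequence: 14 steps (1–10, then 17–20).

Steps most likely to fail:

1. Step 19. The two bisected cation rotamers differ only in whether methyl or the C12 methylene lies over the ring, so alkene geometry may erode. The cation may also be captured at C15 or by water, or lose a proton to a vinylcyclopropane.
Fallback, from 12 back to 27, with alkene and lactone made separately by known reactions: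
   - Displacement of the iodide with lithium acetylide–ethylenediamine in DMSO would give terminal alkyne F1.
   - Zr-catalysed methylalumination (AlMe3, Cp2ZrCl2), conversion to the alanate with n-BuLi and opening of oxirane would give (E)-homoallylic alcohol F2, the geometry following from syn-carbometalation.
   - Dess–Martin oxidation would give β,γ-unsaturated aldehyde F3.
   - Zn-catalysed asymmetric addition of methyl propiolate (Me2Zn, the ProPhenol ligand enantiomer that gives the R carbinol) would set C16 in hydroxy ynoate F4.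
   - Me2CuLi syn-addition at −78 °C with lactonisation on warming would give butenolide allyl ester F5.
   - Pd(PPh3)4 with morpholine removes the allyl group and the sequence rejoins the route at 27.

2. Step 3. β-Scission of the 6-alkoxy radical (C5–C6 cleavage) or opening of the epoxide by the acetic acid formed may compete with the 1,5-hydrogen transfer.
Fallback, from 3 back to 4, by metal-catalysed C–H silylation instead of a radical:
   - Et2SiH2 with [Ir(cod)OMe]2 would give diethylhydrosilyl ether F6.
   - [Rh(cod)Cl]2/Xantphos with norbornene at 100 °C would close oxasilinane F7 by hydroxyl-directed δ-C–H silylation of the 4α-methyl group, the only primary C–H held beside O6 (no γ C–H exists).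
   - Tamao–Fleming oxidation (H2O2, KHCO3, KF) would give primary–secondary diol F8.
   - Mitsunobu cyclodehydration (PPh3, DIAD) closes the tetrahydrofuran and rejoins the route at 4.

3. Step 17. The alkyllithium may attack an allyl ester, silicon may migrate from O8 to C12 before transmetalation, or the ketone may be enolised.
Fallback, from 12 and 20 back to 25, without an organolithium:
   - Co-catalysed Cr-mediated addition of the iodide to aldehyde 20 (CrCl2, cobalt phthalocyanine Co(C32H16N8), DMF) would give secondary cyclopropyl carbinol F9.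
   - Dess–Martin oxidation would give cyclopropyl ketone F10.
   - MeMgBr with CeCl3 at −78 °C adds the C13 methyl group and rejoins the route at 25.

**Further compounds**
F1 | step 19 | terminal alkyne (C12–C≡CH; 6α,8α-bis(OSiEt3), C4′ allyl ester) | C#CCC[C@@H]1[C@@]2(C)CCC[C@@](C)(C(=O)OCC=C)[C@@H]2[C@@H](O[Si](CC)(CC)CC)C[C@@]1(C)O[Si](CC)(CC)CC
F2 | step 19 | (E)-homoallylic alcohol (C16-OH, E-C13=C14) | OCC/C=C(\C)CC[C@@H]1[C@@]2(C)CCC[C@@](C)(C(=O)OCC=C)[C@@H]2[C@@H](O[Si](CC)(CC)CC)C[C@@]1(C)O[Si](CC)(CC)CC
F3 | step 19 | β,γ-unsaturated aldehyde (C16 aldehyde) | O=CC/C=C(\C)CC[C@@H]1[C@@]2(C)CCC[C@@](C)(C(=O)OCC=C)[C@@H]2[C@@H](O[Si](CC)(CC)CC)C[C@@]1(C)O[Si](CC)(CC)CC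
F4 | step 19 | hydroxy ynoate (methyl ester, 16R carbinol) | COC(=O)C#C[C@H](O)C/C=C(\C)CC[C@@H]1[C@@]2(C)CCC[C@@](C)(C(=O)OCC=C)[C@@H]2[C@@H](O[Si](CC)(CC)CC)C[C@@]1(C)O[Si](CC)(CC)CC
F5 | step 19 | butenolide allyl ester (allyl ester of 27) | CC1=CC(=O)O[C@@H]1C/C=C(\C)CC[C@@H]1[C@@]2(C)CCC[C@@](C)(C(=O)OCC=C)[C@@H]2[C@@H](O[Si](CC)(CC)CC)C[C@@]1(C)O[Si](CC)(CC)CC
F6 | step 3 | diethylhydrosilyl ether of 3 | CC(=O)OCC[C@@H]1[C@@]2(C)CCCC(C)(C)[C@@H]2[C@@H](O[SiH](CC)CC)C[C@]13CO3
F7 | step 3 | oxasilinane (O6–SiEt2–C4′) | CC(=O)OCC[C@@H]1[C@@]2(C)CCC[C@@](C)(C[Si](CC)(CC)O3)[C@@H]2[C@@H]3C[C@]14CO4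
F8 | step 3 | diol (C4′-OH, 6α-OH; epoxide and acetate kept) | CC(=O)OCC[C@@H]1[C@@]2(C)CCC[C@@](C)(CO)[C@@H]2[C@@H](O)C[C@]13CO3
F9 | step 17 | secondary cyclopropyl carbinol (C13-OH, no methyl; epimers) | C=CCOC(=O)/C=C(C)\[C@@H]1C[C@H]1C(O)CC[C@@H]2[C@@]3(C)CCC[C@@](C)(C(=O)OCC=C)[C@@H]3[C@@H](O[Si](CC)(CC)CC)C[C@@]2(C)O[Si](CC)(CC)CC
F10 | step 17 | cyclopropyl ketone (C13=O) | C=CCOC(=O)/C=C(C)\[C@@H]1C[C@H]1C(=O)CC[C@@H]2[C@@]3(C)CCC[C@@](C)(C(=O)OCC=C)[C@@H]3[C@@H](O[Si](CC)(CC)CC)C[C@@]2(C)O[Si](CC)(CC)CC
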